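The cyclobutane (C1 = CMe2, C2 = CH–aryl, C2a and C7a = ring-fusion CH; cyclobuta[a]indene numbering) is read as the intramolecular [2+2] adduct of a stilbene C=C and the C=C of an ortho-prenyl group, whose CH2 and CMe2 become C7 and C1. The strategic bond is C2a–C7a, shared by the four- and five-membered rings; it forms first (5-exo) and C1–C2 follows. The precursor is an achiral, silyl-protected 2-prenylstilbene. An enantioselective radical-cation photocycloaddition under a chiral ion-pair photoredox catalyst builds both rings and all three stereocentres in one operation; E/Z isomers converge. The second prenyl group at C3 is added afterwards, so that only one alkene can cyclise.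

Key step: step 7

Numbering used throughout (2,2a,7,7a-tetrahydro-1H-cyclobuta[a]indene): C1 = CMe2, C2 = CH–aryl, C2a = benzylic ring-fusion CH, C3–C6 = benzo CH/C positions (C3 prenyl, C4 OMe, C6 OH in the target), C7 = CH2, C7a = second ring-fusion CH.

Remark (assumption): the sense of induction of the ion-pair catalyst in step 7 cannot be predicted from first principles; both antipodes of the chiral anion are accessible, and the one that delivers the (2S,2aR,7aS) series is to be used.

Step 1
Reactants: 1 1,3-dibromo-5-methoxybenzene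
Product: 3 1,3-dibromo-5-methoxy-2-(3-methylbut-2-en-1-yl)benzene, via aryllithium 2 (not isolated)
Conditions: LDA, THF, −78 °C; then CuBr·SMe2 (cat.), prenyl bromide, −78 → −20 °C
Reagents that add atoms: prenyl bromide (1-bromo-3-methylbut-2-ene), CC(C)=CCBr
Why: Deprotonative lithiation (directed ortho-metalation) should remove the proton flanked by the two bromine atoms, the most acidic C–H of 1, and copper-assisted SN2 allylation of aryllithium 2 at the primary carbon of prenyl bromide then places the prenyl group para to OMe between two equivalent bromines.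

Step 2
Reactants: 3 1,3-dibromo-5-methoxy-2-(3-methylbut-2-en-1-yl)benzene
Product: 6 3-bromo-5-methoxy-2-(3-methylbut-2-en-1-yl)phenol, via aryllithium 4 (not isolated), via lithium aryl(triisopropoxy)borate 5 (not isolated)
Conditions: B(OiPr)3, n-BuLi (1.0 equiv), THF–toluene, −78 °C (in situ quench); then NaOH, H2O2, 0 °C → rt
Reagents that add atoms: hydrogen peroxide, OO
Why: Bromine–lithium exchange with in situ borylation followed by oxidation of the aryl–boron bond (boron-to-oxygen 1,2-shift) should give the phenol; the two bromines of 3 are equivalent, so one equivalent of n-BuLi can lead only to 6, and the trisubstituted alkene is inert to alkaline peroxide.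

Step 3
Reactants: 6 3-bromo-5-methoxy-2-(3-methylbut-2-en-1-yl)phenol
Product: 7 [3-bromo-5-methoxy-2-(3-methylbut-2-en-1-yl)phenoxy](tert-butyl)dimethylsilane
Conditions: TBSCl, imidazole, DMF, rt
Reagents that add atoms: tert-butyldimethylsilyl chloride (TBSCl), CC(C)(C)[Si](C)(C)Cl
Why: Silyl ether formation masks the phenol next to the prenyl group, so that in step 7 it can neither be oxidised nor trap a cation.

Step 4
Reactants: 8 3,4-dihydroxybenzaldehyde
Product: 9 3,4-bis[(tert-butyldimethylsilyl)oxy]benzaldehyde
Conditions: TBSCl (2.2 equiv), imidazole, DMF, rt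
Reagents that add atoms: tert-butyldimethylsilyl chloride (TBSCl), CC(C)(C)[Si](C)(C)Cl
Why: Double silylation of the catechol gives aryl silyl ethers that keep this ring electron-rich for step 7 and tolerate the later organolithium step.

Step 5
Reactants: 9 3,4-bis[(tert-butyldimethylsilyl)oxy]benzaldehyde
Product: 10 4-ethenyl-1,2-bis[(tert-butyldimethylsilyl)oxy]benzene
Conditions: Ph3PCH3Br, NaHMDS, THF, 0 °C → rt
Reagents that add atoms: methyltriphenylphosphonium bromide, C[P+](c1ccccc1)(c1ccccc1)c1ccccc1.[Br-]
Why: Wittig methylenation of the aldehyde with the non-stabilised ylide generated in the flask should give the styrene.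

Step 6
Reactants: 7 [3-bromo-5-methoxy-2-(3-methylbut-2-en-1-yl)phenoxy](tert-butyl)dimethylsilane; 10 4-ethenyl-1,2-bis[(tert-butyldimethylsilyl)oxy]benzene
Product: 11 tert-butyl{3-[(E)-2-{3,4-bis[(tert-butyldimethylsilyl)oxy]phenyl}ethenyl]-5-methoxy-2-(3-methylbut-2-en-1-yl)phenoxy}dimethylsilane
Conditions: Pd2(dba)3 (cat.), [(t-Bu)3PH]BF4 (cat.), Cy2NMe, 1,4-dioxane, 80 °C
Reagents that add atoms: none
Why: Mizoroki–Heck reaction of the ortho-substituted aryl bromide with the styrene (bulky electron-rich phosphine, amine base compatible with aryl silyl ethers) should give the E-stilbene by syn-insertion and syn-β-hydride elimination, while the trisubstituted prenyl alkene does not insert.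

Step 7
Reactants: 11 tert-butyl{3-[(E)-2-{3,4-bis[(tert-butyldimethylsilyl)oxy]phenyl}ethenyl]-5-methoxy-2-(3-methylbut-2-en-1-yl)phenoxy}dimethylsilane
Product: 13 tert-butyl{[(2S,2aR,7aS)-2-{3,4-bis[(tert-butyldimethylsilyl)oxy]phenyl}-4-methoxy-1,1-dimethyl-2,2a,7,7a-tetrahydro-1H-cyclobuta[a]inden-6-yl]oxy}dimethylsilane, via distonic radical cation 12 (not isolated)
Conditions: chiral 9-arylthioxanthylium imidodiphosphorimidate (IDPi) ion pair (2–5 mol %), CH2Cl2, −78 °C, green LEDs, Ar
Reagents that add atoms: none
Why: Proposed new method: the photoexcited thioxanthylium cation oxidises the electron-rich stilbene of 11 to its radical cation, which stays paired with the confined chiral IDPi anion; the tethered prenyl alkene attacks the alkene carbon bound to ring A (5-exo-trig closure of the five-membered ring through the C2a–C7a bond) to give distonic radical cation 12, whose benzylic radical and tertiary cation collapse to the cyclobutane (1,4-closure forming C1–C2, formally 4-exo), and back electron transfer releases 13. The closest known reaction type is the photoredox radical-cation [2+2] cycloaddition of electron-rich aryl alkenes, established without chiral information for tethered styrene–alkene pairs and, with this kind of chiral ion pair, for intermolecular styrene–styrene pairs; the enantioselective intramolecular stilbene/trisubstituted-alkene case is untested. C2a and C7a are necessarily cis because a bicyclo[3.2.0] ring fusion allows nothing else, and the aryl group at C2 should take the exo position, trans to ring A at C2a, as the less hindered outcome of the stepwise closure, so that E- and Z-11 converge on one diastereomer. The absolute configuration is controlled by the anion, which has to select one of two rapidly interconverting mirror-image twisted conformers of the radical cation about the aryl–vinyl bond. The step needs regioselectivity (5-exo attack at the ring-A-bound carbon, not 6-endo at the other), secured by ring size and by the para-silyloxy stabilisation of the resulting benzylic radical, and chemoselectivity, secured because 11 carries a single prenyl group and its neighbouring phenol is silylated so that the tertiary cation cannot be trapped as a chroman.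

Step 8
Reactants: 13 tert-butyl{[(2S,2aR,7aS)-2-{3,4-bis[(tert-butyldimethylsilyl)oxy]phenyl}-4-methoxy-1,1-dimethyl-2,2a,7,7a-tetrahydro-1H-cyclobuta[a]inden-6-yl]oxy}dimethylsilane
Product: 14 tert-butyl{[(2S,2aR,7aS)-2-{3,4-bis[(tert-butyldimethylsilyl)oxy]phenyl}-3-bromo-4-methoxy-1,1-dimethyl-2,2a,7,7a-tetrahydro-1H-cyclobuta[a]inden-6-yl]oxy}dimethylsilane
Conditions: NBS (1.0 equiv), CH2Cl2–MeCN, 0 °C, dark
Reagents that add atoms: N-bromosuccinimide (NBS), O=C1CCC(=O)N1Br
Why: Electrophilic aromatic bromination should occur at C3, which is para to the silyloxy and ortho to the methoxy group of the resorcinol-type ring, whereas C5 is flanked by two oxygen substituents and the catechol-derived ring is less activated; no alkene is left to compete, which is why the second prenyl group is introduced only after this point.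

Step 9
Reactants: 14 tert-butyl{[(2S,2aR,7aS)-2-{3,4-bis[(tert-butyldimethylsilyl)oxy]phenyl}-3-bromo-4-methoxy-1,1-dimethyl-2,2a,7,7a-tetrahydro-1H-cyclobuta[a]inden-6-yl]oxy}dimethylsilane
Product: 16 tert-butyl{[(2S,2aR,7aS)-2-{3,4-bis[(tert-butyldimethylsilyl)oxy]phenyl}-4-methoxy-1,1-dimethyl-3-(3-methylbut-2-en-1-yl)-2,2a,7,7a-tetrahydro-1H-cyclobuta[a]inden-6-yl]oxy}dimethylsilane, via aryllithium 15 (not isolated)
Conditions: t-BuLi (2.1 equiv), THF, −78 °C; then CuBr·SMe2 (cat.), prenyl bromide, −78 → 0 °C
Reagents that add atoms: prenyl bromide (1-bromo-3-methylbut-2-ene), CC(C)=CCBr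
Why: Bromine–lithium exchange followed by copper-assisted SN2 allylation of aryllithium 15 at the primary carbon of prenyl bromide should install the C3 prenyl group without touching the aryl silyl ethers or the stereocentres.

Step 10
Reactants: 16 tert-butyl{[(2S,2aR,7aS)-2-{3,4-bis[(tert-butyldimethylsilyl)oxy]phenyl}-4-methoxy-1,1-dimethyl-3-(3-methylbut-2-en-1-yl)-2,2a,7,7a-tetrahydro-1H-cyclobuta[a]inden-6-yl]oxy}dimethylsilane
Product: 17 4-[(2S,2aR,7aS)-6-hydroxy-4-methoxy-1,1-dimethyl-3-(3-methylbut-2-en-1-yl)-2,2a,7,7a-tetrahydro-1H-cyclobuta[a]inden-2-yl]benzene-1,2-diol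
Conditions: TBAF, AcOH, THF, 0 °C → rt, Ar
Reagents that add atoms: none
Why: Buffered fluoride-mediated desilylation should cleave the three aryl silyl ethers while sparing the prenyl group, the methyl ether and the air-sensitive catechol, and it touches no stereocentre.

Compound list
1 | 1,3-dibromo-5-methoxybenzene | COc1cc(Br)cc(Br)c1 | starting material
2 | (2,6-dibromo-4-methoxyphenyl)lithium (not isolated) | COc1cc(Br)c([Li])c(Br)c1 | intermediate
3 | 1,3-dibromo-5-methoxy-2-(3-methylbut-2-en-1-yl)benzene | COc1cc(Br)c(CC=C(C)C)c(Br)c1 | intermediate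
4 | [3-bromo-5-methoxy-2-(3-methylbut-2-en-1-yl)phenyl]lithium (not isolated) | COc1cc(Br)c(CC=C(C)C)c([Li])c1 | intermediate
5 | lithium [3-bromo-5-methoxy-2-(3-methylbut-2-en-1-yl)phenyl]tri(propan-2-yloxy)borate (not isolated) | [Li+].COc1cc(Br)c(CC=C(C)C)c([B-](OC(C)C)(OC(C)C)OC(C)C)c1 | intermediate
6 | 3-bromo-5-methoxy-2-(3-methylbut-2-en-1-yl)phenol | COc1cc(Br)c(CC=C(C)C)c(O)c1 | intermediate
7 | [3-bromo-5-methoxy-2-(3-methylbut-2-en-1-yl)phenoxy](tert-butyl)dimethylsilane | COc1cc(Br)c(CC=C(C)C)c(O[Si](C)(C)C(C)(C)C)c1 | intermediate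
8 | 3,4-dihydroxybenzaldehyde | O=Cc1ccc(O)c(O)c1 | starting material
9 | 3,4-bis[(tert-butyldimethylsilyl)oxy]benzaldehyde | O=Cc1ccc(O[Si](C)(C)C(C)(C)C)c(O[Si](C)(C)C(C)(C)C)c1 | intermediate
10 | 4-ethenyl-1,2-bis[(tert-butyldimethylsilyl)oxy]benzene | C=Cc1ccc(O[Si](C)(C)C(C)(C)C)c(O[Si](C)(C)C(C)(C)C)c1 | intermediate
11 | tert-butyl{3-[(E)-2-{3,4-bis[(tert-butyldimethylsilyl)oxy]phenyl}ethenyl]-5-methoxy-2-(3-methylbut-2-en-1-yl)phenoxy}dimethylsilane | COc1cc(/C=C/c2ccc(O[Si](C)(C)C(C)(C)C)c(O[Si](C)(C)C(C)(C)C)c2)c(CC=C(C)C)c(O[Si](C)(C)C(C)(C)C)c1 | intermediate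
12 | 1,4-distonic radical cation (not isolated): cis-disubstituted indane carrying the aryl-CH radical on the benzylic carbon and the dimethyl carbocation on the adjacent carbon | COc1cc(O[Si](C)(C)C(C)(C)C)c2c(c1)[C@@H]([CH]c1ccc(O[Si](C)(C)C(C)(C)C)c(O[Si](C)(C)C(C)(C)C)c1)[C@H](C2)[C+](C)C | intermediate
13 | tert-butyl{[(2S,2aR,7aS)-2-{3,4-bis[(tert-butyldimethylsilyl)oxy]phenyl}-4-methoxy-1,1-dimethyl-2,2a,7,7a-tetrahydro-1H-cyclobuta[a]inden-6-yl]oxy}dimethylsilane | COc1cc(O[Si](C)(C)C(C)(C)C)c2c(c1)[C@@H]1[C@H](C2)C(C)(C)[C@H]1c1ccc(O[Si](C)(C)C(C)(C)C)c(O[Si](C)(C)C(C)(C)C)c1 | intermediate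
14 | tert-butyl{[(2S,2aR,7aS)-2-{3,4-bis[(tert-butyldimethylsilyl)oxy]phenyl}-3-bromo-4-methoxy-1,1-dimethyl-2,2a,7,7a-tetrahydro-1H-cyclobuta[a]inden-6-yl]oxy}dimethylsilane | COc1cc(O[Si](C)(C)C(C)(C)C)c2c(c1Br)[C@@H]1[C@H](C2)C(C)(C)[C@H]1c1ccc(O[Si](C)(C)C(C)(C)C)c(O[Si](C)(C)C(C)(C)C)c1 | intermediate
15 | C3-aryllithium derived from 14 (not isolated) | COc1cc(O[Si](C)(C)C(C)(C)C)c2c(c1[Li])[C@@H]1[C@H](C2)C(C)(C)[C@H]1c1ccc(O[Si](C)(C)C(C)(C)C)c(O[Si](C)(C)C(C)(C)C)c1 | intermediate
16 | tert-butyl{[(2S,2aR,7aS)-2-{3,4-bis[(tert-butyldimethylsilyl)oxy]phenyl}-4-methoxy-1,1-dimethyl-3-(3-methylbut-2-en-1-yl)-2,2a,7,7a-tetrahydro-1H-cyclobuta[a]inden-6-yl]oxy}dimethylsilane | COc1cc(O[Si](C)(C)C(C)(C)C)c2c(c1CC=C(C)C)[C@@H]1[C@H](C2)C(C)(C)[C@H]1c1ccc(O[Si](C)(C)C(C)(C)C)c(O[Si](C)(C)C(C)(C)C)c1 | intermediate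
17 | 4-[(2S,2aR,7aS)-6-hydroxy-4-methoxy-1,1-dimethyl-3-(3-methylbut-2-en-1-yl)-2,2a,7,7a-tetrahydro-1H-cyclobuta[a]inden-2-yl]benzene-1,2-diol (CNP0236667.1) | COc1cc(O)c2c(c1CC=C(C)C)[C@@H]1[C@H](C2)C(C)(C)[C@H]1c1ccc(O)c(O)c1 | target

Total step count: 10.
Longest linear sequence: 8 steps (steps 1, 2, 3, 6, 7, 8, 9, 10); steps 4 and 5 form the two-step side branch to styrene 10.

Steps most likely to fail

Step 7 (Proposed new method). The chiral counter-anion may discriminate poorly between the two mirror-image twisted conformers of the radical cation in this intramolecular setting, giving low enantiofacial selectivity. The distonic radical cation may also be intercepted (proton loss, arene capture) before the cyclobutane closes. Fallback with known chemistry: setting out from 11, the radical-cation [2+2] cycloaddition is run without chiral information under established Ru(bpz)3 photoredox conditions (visible light, air as co-oxidant, CH2Cl2, rt). This should give 13 together with its mirror image, the (2R,2aS,7aR)-enantiomer of 13 F1, as a racemate. The two are separated by preparative chromatography on a chiral stationary phase (SFC), and the route is rejoined at 13.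

Step 1. Capture of the hindered 2,6-dibromoaryllithium 2 by the allylic bromide may be slow, so that loss of LiBr to an aryne on warming or γ-attack (leading to the 1,1-dimethylallyl isomer) competes. Fallback: setting out from 1, the same lithiation is quenched with allyl bromide, for which α- and γ-attack give the same product, to give 2-allyl-1,3-dibromo-5-methoxybenzene F2. Olefin cross-metathesis of F2 with excess 2-methylbut-2-ene (second-generation ruthenium benzylidene catalyst, CH2Cl2, 40 °C) then builds the trisubstituted alkene and returns to the route at 3.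

Step 9. The hindered aryllithium 15 may be protonated before it is alkylated (returning 13), and γ-attack on prenyl bromide may compete on this late, valuable intermediate. Fallback: setting out from 14, a ligand-controlled α-selective Suzuki–Miyaura coupling with 3-methylbut-2-enylboronic acid pinacol ester (Pd precatalyst with a bulky biarylphosphine, aqueous K3PO4, THF, 40 °C) avoids the organolithium altogether and returns to the route at 16; it makes no compound that the list does not hold (F0).

Further compounds
F1 | step 7 | tert-butyl{[(2R,2aS,7aR)-2-{3,4-bis[(tert-butyldimethylsilyl)oxy]phenyl}-4-methoxy-1,1-dimethyl-2,2a,7,7a-tetrahydro-1H-cyclobuta[a]inden-6-yl]oxy}dimethylsilane (enantiomer of 13) | COc1cc(O[Si](C)(C)C(C)(C)C)c2c(c1)[C@H]1[C@@H](C2)C(C)(C)[C@@H]1c1ccc(O[Si](C)(C)C(C)(C)C)c(O[Si](C)(C)C(C)(C)C)c1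
F2 | step 1 | 2-allyl-1,3-dibromo-5-methoxybenzene | COc1cc(Br)c(CC=C)c(Br)c1
F0 | step 9 | none | none
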